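**Numbering used throughout:** 1 5-bromopentanoyl chloride; 2 pentylmagnesium bromide; 3 bromo ketone; 4 bromo ketal; 5 3-methoxyphenylmagnesium bromide; 6 (S)-epichlorohydrin; 7 chlorohydrin; 8 epoxide; 9 Grignard reagent of 4; 10 ketal alcohol; 11 ketal acetate; 12 keto acetate; 13 bis(pinacolato)diboron; 14 aryl boronate; 15 target. Chain atoms are C1 (benzylic) to C13; ring positions are numbered as in 15 (ring C1 chain, C3 OH, C5 OMe).

Assumption: the Grignard reagents 2 and 5 are used as commercial THF solutions, and 6 is used in high enantiomeric purity, because the configuration of C2 in 15 derives from it alone.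

## Analysis of the target

Target 15 is an open tridecane chain whose only ring is the arene on C1. The chain carries an acetoxy group at C2 and a ketone at C8, and the ring carries a free OH at C3 and a methoxy group at C5. C2 is the only stereocentre and is R (O > C1 > C3 > H). It has no partner to relate to, so it must be set absolutely, and it lies between two methylene groups of similar size, which makes it a poor subject for reagent-controlled induction. The sensitive groups are the secondary acetate (hydroxide, hydroperoxide, organometallics), the enolisable dialkyl ketone (organometallics, hydrides, peroxy acids) and the electron-rich phenol (oxidants). The difficulty lies less in the skeleton than in keeping three oxygen functions apart: one ring oxygen methylated, the other free, and the acetyl group on the aliphatic oxygen only. The strategy rests on the fact that ring C3 is meta to both ring C1 and ring C5. In 12, which lacks the C3 oxygen, C2–H lies next to the chain, C4–H next to OMe and C6–H between both, and only C3–H has hydrogen on both neighbouring carbons. A sterically governed C–H functionalisation can therefore single out C3, so the phenol oxygen can be introduced last, on a molecule that already holds the acetate and the ketone.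

## Retrosynthetic reasoning

**Ring C3–O.** Target 15 is traced back to aryl boronate 14. Cutting this bond last means that no free phenol exists while the acetate is installed, so no phenol protecting group is needed. The forward reaction must replace boron by oxygen at the same carbon without touching the acetate or the ketone.

**Ring C3–B (key disconnection).** Boronate 14 is traced back to keto acetate 12 and diboron 13. The cut is made at a C–H bond rather than at a pre-installed oxygen or halogen because the monofunctional 3-methoxyphenyl unit is cheap and C3–H is the only unhindered ring C–H. The forward reaction must borylate one of four ring C–H bonds and leave sp3 C–H bonds, the ester and the ketone alone.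

**Functional group adjustment.** Keto acetate 12 comes from ketal acetate 11 by ketal hydrolysis, and 11 from ketal alcohol 10 by acetylation. The ketone is masked only because the chain is introduced as a carbanion. It is released before the borylation so that the last two steps need no acid.

**C3–C4.** Alcohol 10 is cut into epoxide 8 and Grignard reagent 9, which derives from bromo ketal 4. Cutting here turns C2 into the carbinol carbon of a terminal epoxide, so the stereocentre can come from the chiral pool. It also places the carbanion four methylenes from the masked ketone, a spacing available from acid chloride 1. The forward reaction must open the epoxide only at its terminal carbon.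

**Aryl–C1 and the epoxide.** Epoxide 8 comes from chlorohydrin 7 by ring closure, and 7 from aryl Grignard reagent 5 and (S)-epichlorohydrin 6. The three carbons C1–C2–C3 are those of 6, and its two ends are attacked in turn by two carbon nucleophiles. The order fixes the configuration: aryl first and chain second gives R at C2 from 6, and the reverse order would give S. Using the simple reagent 5 on 6 and the more valuable reagent 9 on 8 is also the economical order.

**C8–C9.** Bromo ketal 4 comes from bromo ketone 3 by ketalisation, and 3 from acid chloride 1 and pentyl Grignard reagent 2. The acyl–alkyl bond is the obvious cut because both halves are commercial and the bromide needed for reagent 9 is already in 1.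

## Alternatives that were turned down

**Alternative 1: enzymatic Baeyer–Villiger ring expansion.**
- Disconnection: the C2–O bond, with the whole C2–C8 segment taken from a seven-membered carbocycle.
- Forward key step: racemic 2-[(3-hydroxy-5-methoxyphenyl)methyl]cycloheptan-1-one A1 would be oxidised by a Baeyer–Villiger monooxygenase at a pH where its α-centre racemises. Oxygen is inserted with retention on the substituted side, and the racemate is drained into (R)-8-[(3-hydroxy-5-methoxyphenyl)methyl]oxocan-2-one A2. The lactone carbonyl is the future C8 and its five ring methylenes are C3–C7. Aminolysis to an amide, addition of 2 and acetylation would finish the chain.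
- For: one catalytic step turns a racemate into the C2–O stereocentre, and the carbon framework comes from a simple enolate alkylation. On this point it is more elegant than buying the stereocentre.
- Against: enzymes of this class are tuned to four- to six-membered ketones. Acceptance of a seven-membered ketone with a large phenolic arylmethyl group, and the sense and level of enantioselectivity, cannot be predicted from structure. Racemisation of a plain α-alkyl ketone is slow at a pH the enzyme tolerates, so the process may fall back to a kinetic resolution that loses half the material. A2 is a medium-ring lactone prone to hydrolysis and oligomerisation. Its free phenol must be kept apart from the C2–OH on acetylation, and the mono-methylated dihydroxyarene must be made beforehand.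
- Comparison: this plan depends on enzyme screening. In the chosen route the selectivity of step 8 follows from the substitution pattern of 12, and the configuration of C2 comes fixed with 6.

**Alternative 2: building the arene by Michael–Claisen annulation.**
- Disconnection: two C–C bonds of the aromatic ring itself.
- Forward key step: dimethyl malonate A4 adds to the β-carbon of (R,E)-6-[(tert-butyldimethylsilyl)oxy]heptadec-3-ene-2,12-dione A3, and the methyl ketone enolate closes onto an ester group. Saponification and decarboxylation give (R)-5-[2-(tert-butyldimethylsilyloxy)-8-oxotridecyl]cyclohexane-1,3-dione A5. Oxidative aromatisation, methylation of one oxygen, silyl removal and acetylation would follow.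
- For: the 1,3,5-pattern is assembled with no regiochemical question, from very cheap components and without a noble metal. On certainty of ring substitution it is at least as strong as C–H borylation.
- Against: A3 holds a second enolisable ketone (the future C8) that competes in the alkoxide-mediated condensation. Its silyloxy group sits next to the γ-carbon of the enone, so dienolate formation can expel it (vinylogous E1cB). After aromatisation, methylation must be stopped at one oxygen, and the aliphatic OH must then be acetylated beside a free phenol. These are the differentiation problems the chosen route avoids. The stereocentre must still be made separately for A3.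
- Comparison: the operations after the annulation alone outnumber the whole end-game of the chosen route, which buys the arene and adds one oxygen.

**Alternative 3: nickel enantioconvergent alkyl–alkyl coupling.**
- Disconnection: the C2–C3 bond.
- Forward key step: racemic 2-[3-(benzyloxy)-5-methoxyphenyl]-1-bromoethyl acetate A6 and (6-oxoundecyl)zinc iodide A7 would be joined by a chiral nickel bis(oxazoline) catalyst through an α-acetoxyalkyl radical. Both enantiomers of A6 converge on (R)-1-[3-(benzyloxy)-5-methoxyphenyl]-8-oxotridecan-2-yl acetate A8, and hydrogenolysis of the benzyl ether would give 15.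
- For: the C2–C3 bond, the stereocentre and the acetate arrive in one step, and the zinc reagent tolerates the free ketone, so no ketal is needed. On step economy and convergence this is the stronger plan.
- Against: A6 derives from an arylacetaldehyde, a class that enolises and self-condenses readily, and A6 can lose HBr to a conjugated enol acetate. The catalyst must tell an arylmethyl from an alkyl branch at the radical centre, and the enantiomeric purity reached on this substrate cannot be predicted. The arene must carry both oxygens from the start, one of them protected, and a deprotection is added at the end.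
- Comparison: the chosen route offers in exchange a configuration that is secure from 6 with no enantio-determining step, a cheap 3-methoxyphenyl building block and no phenol protecting group.

Key step: step 8

## Route

Step 1
Reactants: 1 5-bromopentanoyl chloride; 2 pentylmagnesium bromide
Product: 3 1-bromodecan-5-one
Conditions: Fe(acac)3 (3 mol%), THF, −78 °C; aq. NH4Cl
Reagents that add atoms: none
Why: Iron-catalysed acylation of a Grignard reagent by an acid chloride; at −78 °C acyl transfer is much faster than addition to the ketone formed or attack at the primary C–Br bond, so the reaction should stop at 3.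

Step 2
Reactants: 3 1-bromodecan-5-one
Product: 4 2-(4-bromobutyl)-2-pentyl-1,3-dioxolane
Conditions: HOCH2CH2OH, TsOH·H2O (cat.), toluene, reflux, Dean–Stark
Reagents that add atoms: ethane-1,2-diol, OCCO
Why: Acid-catalysed ketalisation driven by azeotropic removal of water; the ketal masks C8 against the organomagnesium chemistry of step 5, and the primary bromide is inert to the diol under acid.

Step 3
Reactants: 5 3-methoxyphenylmagnesium bromide; 6 (S)-epichlorohydrin
Product: 7 (S)-1-chloro-3-(3-methoxyphenyl)propan-2-ol
Conditions: CuI (10 mol%), THF, −40 → −20 °C; aq. NH4Cl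
Reagents that add atoms: none
Why: Copper-catalysed opening of an epoxide by a Grignard reagent, SN2 at the unsubstituted oxirane carbon, which becomes C1; the stereocentre of 6 is not a reaction site and is carried over unchanged, and the C–Cl bond is kept for step 4.

Step 4
Reactants: 7 (S)-1-chloro-3-(3-methoxyphenyl)propan-2-ol
Product: 8 (S)-2-[(3-methoxyphenyl)methyl]oxirane
Conditions: NaOH (powdered), Et2O, rt
Reagents that add atoms: none
Why: Intramolecular Williamson etherification (3-exo-tet); the C2 alkoxide displaces chloride from the primary carbon, so no bond to the stereocentre is broken and the oxirane now spans C2 and the future C3.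

Step 5
Reactants: 4 2-(4-bromobutyl)-2-pentyl-1,3-dioxolane; 8 (S)-2-[(3-methoxyphenyl)methyl]oxirane
Product: 10 (R)-1-(3-methoxyphenyl)-7-(2-pentyl-1,3-dioxolan-2-yl)heptan-2-ol, via Grignard reagent 9 (not isolated)
Conditions: Mg, I2 (cat.), THF, 45 °C; then CuI (10 mol%), 8, −30 → 0 °C; aq. NH4Cl
Reagents that add atoms: magnesium, [Mg] (held only in 9; lost on work-up)
Why: Grignard formation, then copper-catalysed SN2 opening of the monosubstituted epoxide at its terminal carbon, which forms C3–C4; C2 is again untouched and reads R because benzyl outranks the new alkyl branch, and the cyclic ketal is inert to the organometallic.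

Step 6
Reactants: 10 (R)-1-(3-methoxyphenyl)-7-(2-pentyl-1,3-dioxolan-2-yl)heptan-2-ol
Product: 11 (R)-1-(3-methoxyphenyl)-7-(2-pentyl-1,3-dioxolan-2-yl)heptan-2-yl acetate
Conditions: Ac2O, Et3N, DMAP (cat.), CH2Cl2, 0 °C → rt
Reagents that add atoms: acetic anhydride, CC(=O)OC(C)=O
Why: DMAP-catalysed acylation of a secondary alcohol; the C2–O bond is not broken, so the configuration is retained, and the ketal is stable to the basic medium.

Step 7
Reactants: 11 (R)-1-(3-methoxyphenyl)-7-(2-pentyl-1,3-dioxolan-2-yl)heptan-2-yl acetate
Product: 12 (R)-1-(3-methoxyphenyl)-8-oxotridecan-2-yl acetate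
Conditions: pyridinium p-toluenesulfonate (cat.), acetone/H2O, 55 °C
Reagents that add atoms: water, O
Why: Acid-catalysed ketal hydrolysis; the weak acid should not cleave the secondary acetate, and C2 carries no acidic hydrogen.

Step 8
Reactants: 12 (R)-1-(3-methoxyphenyl)-8-oxotridecan-2-yl acetate; 13 bis(pinacolato)diboron
Product: 14 (R)-1-[3-methoxy-5-(4,4,5,5-tetramethyl-1,3,2-dioxaborolan-2-yl)phenyl]-8-oxotridecan-2-yl acetate
Conditions: 13 (1.0 equiv), [Ir(OMe)(cod)]2 (1.5 mol%), 4,4'-di-tert-butyl-2,2'-bipyridine (dtbpy, 3 mol%), THF, 60 °C, Ar
Reagents that add atoms: none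
Why: Iridium-catalysed arene C–H borylation. The monovalent iridium precatalyst, dtbpy and 13 form the trivalent iridium tris(boryl) complex (dtbpy)Ir(Bpin)3; it cleaves an arene C–H bond by oxidative addition to a pentavalent iridium aryl hydride, C–B reductive elimination releases 14, and 13 restores the tris(boryl) complex with loss of HBpin. The closest known reaction type is the sterically controlled borylation of 1,3-disubstituted arenes, 3-alkyl methoxyarenes among them, at the position meta to both groups. No ring is closed and no stereocentre is formed; C2 is two atoms from the ring and takes no part. The step needs site selectivity among the four ring C–H bonds of 12, and the substrate secures it: the crowded tris(boryl) centre does not cleave a C–H bond next to a substituent, which excludes ring C2 (next to the chain), C4 (next to OMe) and C6 (between both) and leaves only C3. A second borylation should not follow, since every remaining ring C–H is then ortho to a substituent. Chemoselectivity is also needed: sp3 C–H bonds, the benzylic ones included, react far more slowly than an unhindered arene C–H, esters and dialkyl ketones are spectators with 13 as the boron source, and a moderate temperature with one equivalent of 13 limits reduction of the ketone by the HBpin formed.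

Step 9
Reactants: 14 (R)-1-[3-methoxy-5-(4,4,5,5-tetramethyl-1,3,2-dioxaborolan-2-yl)phenyl]-8-oxotridecan-2-yl acetate
Product: 15 (R)-1-(3-hydroxy-5-methoxyphenyl)-8-oxotridecan-2-yl acetate
Conditions: KHSO5 (1.05 equiv, as 2KHSO5·KHSO4·K2SO4), acetone/H2O, rt, 10 min; aq. NaHSO3
Reagents that add atoms: potassium peroxymonosulfate, [K+].[O-]S(=O)(=O)OO
Why: Oxidative ipso-hydroxylation of an aryl boronate; the peroxide oxygen adds to boron, the aryl group migrates from boron to oxygen with loss of sulfate, and the aryl borate hydrolyses, so the OH appears exactly where boron was. The short contact time at acidic pH should leave the acetate and the ketone untouched.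

## Compound list

1 | 5-bromopentanoyl chloride | O=C(Cl)CCCCBr | starting material
2 | pentylmagnesium bromide | CCCCC[Mg]Br | starting material
3 | 1-bromodecan-5-one | CCCCCC(=O)CCCCBr | intermediate
4 | 2-(4-bromobutyl)-2-pentyl-1,3-dioxolane | CCCCCC1(CCCCBr)OCCO1 | intermediate
5 | 3-methoxyphenylmagnesium bromide | COc1cccc([Mg]Br)c1 | starting material
6 | (S)-epichlorohydrin | ClC[C@@H]1CO1 | starting material
7 | (S)-1-chloro-3-(3-methoxyphenyl)propan-2-ol | ClC[C@@H](O)Cc1cccc(OC)c1 | intermediate
8 | (S)-2-[(3-methoxyphenyl)methyl]oxirane | COc1cccc(C[C@H]2CO2)c1 | intermediate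
9 | [4-(2-pentyl-1,3-dioxolan-2-yl)butyl]magnesium bromide (formed in the flask, not isolated) | CCCCCC1(CCCC[Mg]Br)OCCO1 | intermediate
10 | (R)-1-(3-methoxyphenyl)-7-(2-pentyl-1,3-dioxolan-2-yl)heptan-2-ol | CCCCCC1(CCCCC[C@@H](O)Cc2cccc(OC)c2)OCCO1 | intermediate
11 | (R)-1-(3-methoxyphenyl)-7-(2-pentyl-1,3-dioxolan-2-yl)heptan-2-yl acetate | CCCCCC1(CCCCC[C@H](Cc2cccc(OC)c2)OC(C)=O)OCCO1 | intermediate
12 | (R)-1-(3-methoxyphenyl)-8-oxotridecan-2-yl acetate | CCCCCC(=O)CCCCC[C@H](Cc1cccc(OC)c1)OC(C)=O | intermediate
13 | bis(pinacolato)diboron | CC1(C)OB(OC1(C)C)B1OC(C)(C)C(C)(C)O1 | starting material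
14 | (R)-1-[3-methoxy-5-(4,4,5,5-tetramethyl-1,3,2-dioxaborolan-2-yl)phenyl]-8-oxotridecan-2-yl acetate | CCCCCC(=O)CCCCC[C@H](Cc1cc(OC)cc(B2OC(C)(C)C(C)(C)O2)c1)OC(C)=O | intermediate
15 | (R)-1-(3-hydroxy-5-methoxyphenyl)-8-oxotridecan-2-yl acetate | CCCCCC(=O)CCCCC[C@H](Cc1cc(O)cc(OC)c1)OC(C)=O | target

## Step count and risks

Total: 9 steps. Longest linear sequence: 7 steps (steps 1, 2, 5, 6, 7, 8, 9 from 1; the branch from 5 and 6 through steps 3, 4, 5, 6, 7, 8, 9 is equally long).

**Step 8 (key step).** The most likely failure is reduction or O-borylation of the C8 ketone by the HBpin co-product at the iridium centre, or stalling of the catalyst before full conversion. Loss of site selectivity through borylation next to the small methoxy group is a lesser risk. Fallback: abandon the C–H route and carry a halogen at ring C3 from the start. Setting out from 6, 1,3-dibromo-5-methoxybenzene F1 would be converted by Br/Mg exchange (iPrMgCl·LiCl, THF, −15 °C) into (3-bromo-5-methoxyphenyl)magnesium chloride F2. This is taken through the chemistry of steps 3 to 7 unchanged, giving in turn: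
- (S)-1-(3-bromo-5-methoxyphenyl)-3-chloropropan-2-ol F3;
- (S)-2-[(3-bromo-5-methoxyphenyl)methyl]oxirane F4;
- (R)-1-(3-bromo-5-methoxyphenyl)-7-(2-pentyl-1,3-dioxolan-2-yl)heptan-2-ol F5, formed with 9;
- (R)-1-(3-bromo-5-methoxyphenyl)-7-(2-pentyl-1,3-dioxolan-2-yl)heptan-2-yl acetate F6;
- (R)-1-(3-bromo-5-methoxyphenyl)-8-oxotridecan-2-yl acetate F7.

Miyaura borylation of F7 (Pd(dppf)Cl2, 13, KOAc, dioxane, 85 °C) then gives 14, where the route is rejoined before step 9. The position of boron is then fixed by the C–Br bond and not by sterics.

**Step 9.** The most likely failure is oxidation beyond the phenol, since the product is an electron-rich 1,3-dioxygenated arene, or peroxide attack at the C8 ketone (Baeyer–Villiger-type insertion) if the contact time is not kept short. Fallback: keep C8 masked until the ring oxygen is in place. Setting out from 11, the conditions of step 8 would give (R)-1-[3-methoxy-5-(4,4,5,5-tetramethyl-1,3,2-dioxaborolan-2-yl)phenyl]-7-(2-pentyl-1,3-dioxolan-2-yl)heptan-2-yl acetate F8. Oxidation with NaBO3·4H2O (THF/H2O, rt), a milder oxidant that the ketal tolerates, would give (R)-1-(3-hydroxy-5-methoxyphenyl)-7-(2-pentyl-1,3-dioxolan-2-yl)heptan-2-yl acetate F9. The hydrolysis of step 7 applied to F9 gives 15. The same change of order also removes the ketone from the borylation if it proves to be the problem there.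

**Step 5.** The most likely failure is loss of material through Wurtz coupling while 9 is formed and through halohydrin formation from 8 by magnesium halide. Fallback: replace the Grignard reagent by a sulfone-stabilised carbanion. Setting out from 4, displacement with PhSO2Na (DMF, 60 °C) gives 2-[4-(benzenesulfonyl)butyl]-2-pentyl-1,3-dioxolane F10. Its α-lithio derivative (nBuLi, THF/DMPU, −78 °C → rt) opens 8 at the terminal carbon to give (2S,4RS)-4-(benzenesulfonyl)-1-(3-methoxyphenyl)-7-(2-pentyl-1,3-dioxolan-2-yl)heptan-2-ol F11. The arrangement at C2 is that of 10; the descriptor reads S only because the sulfonyl-bearing branch outranks benzyl. Reductive desulfonylation (Na(Hg), Na2HPO4, MeOH) returns to the route at 10.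

**Step 3.** The most likely failure is erosion of enantiomeric purity through competing attack at the C–Cl carbon, which leads to the enantiomeric epoxide after closure, or double arylation after premature ring closure of the magnesium alkoxide. Fallback: set C2 by resolution and not from 6. Setting out from 5, allylation (allyl bromide, THF, 0 °C) gives 1-methoxy-3-(prop-2-en-1-yl)benzene F12, and epoxidation (mCPBA, CH2Cl2) gives racemic 2-[(3-methoxyphenyl)methyl]oxirane F13. Hydrolytic kinetic resolution with (S,S)-(salen)Co(OAc) (0.5 mol%, 0.55 equiv H2O) should leave 8 beside (R)-3-(3-methoxyphenyl)propane-1,2-diol F14, from which it is separated by distillation. The (S,S) assignment is from memory of how this catalyst behaves with alkyl oxiranes and should be confirmed; what matters is the enantiomer that hydrolyses the (R)-epoxide. The route is rejoined at 8.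

**Step 1.** The most likely failure is over-addition to the tertiary alcohol or coupling at the C–Br bond if the acylation is not fast enough. Fallback: go through the N-methoxy-N-methylamide. Setting out from 1, acylation of N,O-dimethylhydroxylamine hydrochloride (K2CO3, CH2Cl2/H2O, 0 °C) gives 5-bromo-N-methoxy-N-methylpentanamide F15. Its magnesium chelate with 2 (THF, 0 °C) collapses to the ketone only on work-up, so over-addition is excluded, and the route is rejoined at 3.

## Further compounds

F1 | step 8 | 1,3-dibromo-5-methoxybenzene | COc1cc(Br)cc(Br)c1
F2 | step 8 | (3-bromo-5-methoxyphenyl)magnesium chloride | COc1cc(Br)cc([Mg]Cl)c1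
F3 | step 8 | (S)-1-(3-bromo-5-methoxyphenyl)-3-chloropropan-2-ol | ClC[C@@H](O)Cc1cc(Br)cc(OC)c1
F4 | step 8 | (S)-2-[(3-bromo-5-methoxyphenyl)methyl]oxirane | COc1cc(Br)cc(C[C@H]2CO2)c1
F5 | step 8 | (R)-1-(3-bromo-5-methoxyphenyl)-7-(2-pentyl-1,3-dioxolan-2-yl)heptan-2-ol | CCCCCC1(CCCCC[C@@H](O)Cc2cc(Br)cc(OC)c2)OCCO1
F6 | step 8 | (R)-1-(3-bromo-5-methoxyphenyl)-7-(2-pentyl-1,3-dioxolan-2-yl)heptan-2-yl acetate | CCCCCC1(CCCCC[C@H](Cc2cc(Br)cc(OC)c2)OC(C)=O)OCCO1
F7 | step 8 | (R)-1-(3-bromo-5-methoxyphenyl)-8-oxotridecan-2-yl acetate | CCCCCC(=O)CCCCC[C@H](Cc1cc(Br)cc(OC)c1)OC(C)=O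
F8 | step 9 | (R)-1-[3-methoxy-5-(4,4,5,5-tetramethyl-1,3,2-dioxaborolan-2-yl)phenyl]-7-(2-pentyl-1,3-dioxolan-2-yl)heptan-2-yl acetate | CCCCCC1(CCCCC[C@H](Cc2cc(OC)cc(B3OC(C)(C)C(C)(C)O3)c2)OC(C)=O)OCCO1
F9 | step 9 | (R)-1-(3-hydroxy-5-methoxyphenyl)-7-(2-pentyl-1,3-dioxolan-2-yl)heptan-2-yl acetate | CCCCCC1(CCCCC[C@H](Cc2cc(O)cc(OC)c2)OC(C)=O)OCCO1
F10 | step 5 | 2-[4-(benzenesulfonyl)butyl]-2-pentyl-1,3-dioxolane | CCCCCC1(CCCCS(=O)(=O)c2ccccc2)OCCO1
F11 | step 5 | (2S,4RS)-4-(benzenesulfonyl)-1-(3-methoxyphenyl)-7-(2-pentyl-1,3-dioxolan-2-yl)heptan-2-ol | CCCCCC1(CCCC(C[C@@H](O)Cc2cccc(OC)c2)S(=O)(=O)c2ccccc2)OCCO1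
F12 | step 3 | 1-methoxy-3-(prop-2-en-1-yl)benzene | COc1cccc(CC=C)c1
F13 | step 3 | racemic 2-[(3-methoxyphenyl)methyl]oxirane | COc1cccc(CC2CO2)c1
F14 | step 3 | (R)-3-(3-methoxyphenyl)propane-1,2-diol | OC[C@H](O)Cc1cccc(OC)c1
F15 | step 1 | 5-bromo-N-methoxy-N-methylpentanamide | CON(C)C(=O)CCCCBr
A1 | alternative 1 | racemic 2-[(3-hydroxy-5-methoxyphenyl)methyl]cycloheptan-1-one | COc1cc(O)cc(CC2CCCCCC2=O)c1
A2 | alternative 1 | (R)-8-[(3-hydroxy-5-methoxyphenyl)methyl]oxocan-2-one | O=C1CCCCC[C@H](Cc2cc(O)cc(OC)c2)O1
A3 | alternative 2 | (R,E)-6-[(tert-butyldimethylsilyl)oxy]heptadec-3-ene-2,12-dione | CCCCCC(=O)CCCCC[C@H](C/C=C/C(C)=O)O[Si](C)(C)C(C)(C)C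
A4 | alternative 2 | dimethyl malonate | COC(=O)CC(=O)OC
A5 | alternative 2 | (R)-5-[2-(tert-butyldimethylsilyloxy)-8-oxotridecyl]cyclohexane-1,3-dione | CCCCCC(=O)CCCCC[C@H](CC1CC(=O)CC(=O)C1)O[Si](C)(C)C(C)(C)C
A6 | alternative 3 | racemic 2-[3-(benzyloxy)-5-methoxyphenyl]-1-bromoethyl acetate | CC(=O)OC(Br)Cc1cc(OC)cc(OCc2ccccc2)c1
A7 | alternative 3 | (6-oxoundecyl)zinc iodide | CCCCCC(=O)CCCCC[Zn]I
A8 | alternative 3 | (R)-1-[3-(benzyloxy)-5-methoxyphenyl]-8-oxotridecan-2-yl acetate | CCCCCC(=O)CCCCC[C@H](Cc1cc(OCc2ccccc2)cc(OC)c1)OC(C)=O
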